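**Retrosynthetic overview**

1. The target is ring A (the phenol arene C4a–C5–C6–C7–C8–C8a) fused to ring B (the δ-lactone O2–C1–C8a–C4a–C4–C3). Its only stereocentre is C3 (R), which carries the (E)-pentadec-6-enyl chain. The phenol is unmasked last from its methyl ether.
2. Key disconnection: C4–C4a and O2–C3 are formed together. An ortho-carboxyaryl radical annulates onto the terminal alkene of (E)-heptadeca-1,8-diene under chiral copper catalysis; this closes ring B and sets C3.
3. Enabling feature: in ring B the carboxyl oxygen O2 and the arene carbon C4a are 1,4-related through C1 and C8a. A benzoic acid with a radical precursor (N2+) at C4a is therefore a four-atom C,O partner for the two-carbon unit C4=C3. C3 bears only an unfunctionalised chain, and the other alkene (C6′=C7′) is remote and 1,2-disubstituted.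
4. The diene comes from elaidic acid by dehydrodecarboxylation, so C4, C3 and the whole chain with its E alkene arrive in one piece. Ring A is bought as 2-amino-6-methoxybenzoic acid; ring B is the only ring formed.

Key step: step 2

Assumption: the sense of asymmetric induction of the bis(oxazoline)–copper catalyst on this new substrate class cannot be predicted, so the ligand is used in the enantiomeric form that delivers the (R)-lactone; the same holds for the diboration ligand in the fallbacks.

**Step 1**
Reactants: 1 elaidic acid [(E)-octadec-9-enoic acid]
Product: 2 (E)-heptadeca-1,8-diene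
Conditions: 9-mesitylacridine (10 mol%), Co(dmgH)2(py)Cl (5 mol%), CH2Cl2–MeCN, 400 nm LED, rt
Reagents that add atoms: none
Why: Photocatalytic dehydrodecarboxylation, a known acridine/cobaloxime conversion of fatty acids into terminal alkenes, in which the acid–acridine complex gives the acyloxy radical, CO2 is lost, and the cobaloxime removes the β-hydrogen of the primary C17 radical and releases H2, so the terminal alkene should form without touching the remote E alkene and no stereocentre is involved.

**Step 2**
Reactants: 2 (E)-heptadeca-1,8-diene; 3 2-amino-6-methoxybenzoic acid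
Product: 5 (R)-8-methoxy-3-[(E)-pentadec-6-en-1-yl]isochroman-1-one, via 2-diazonio-6-methoxybenzoate 4 (not isolated)
Conditions: 3 (1.5 equiv), t-BuONO, CF3CO2H (cat.), THF, 0 °C (4 kept as a cold slurry, never dried); then slow addition to 2, Cu(MeCN)4PF6 (10 mol%), t-Bu-Box (12 mol%, using the enantiomer that gives (R)-5), MeCN–EtOAc, 0 °C → rt
Reagents that add atoms: none
Why: Proposed new method: monovalent copper, holding 4 through its carboxylate, reduces the diazonium group by single-electron transfer to an ortho-carboxylatoaryl radical (loss of N2) that adds to the terminal CH2 of 2 and so forms C4–C4a, and the secondary C3 radical is then captured by the carboxylate-bearing divalent copper to give a seven-membered trivalent-copper alkyl carboxylate that forms O2–C3 by reductive elimination and returns monovalent copper. The closest known reaction type is the copper/bis(oxazoline)-catalysed enantioselective radical oxyarylation of alkenoic acids with arenediazonium salts (a Meerwein arylation ended by C–O bond formation at copper), together with the copper-catalysed lactonization of unactivated secondary radicals derived from pent-4-enoic acids; new here are the intermolecular unactivated alkene and the carboxylate sitting on the aryl radical instead of on the alkene. Ring B closes by a net [4+2] radical annulation whose ring-forming event is a 6-exo-type C–O closure at C3. The C3 stereocentre is controlled by the C2-symmetric bis(oxazoline) on copper, which must select one face of the prochiral radical (H against the C1′ chain) while the radical is tethered to the metal through the carboxylate; this catalyst control at a non-benzylic secondary radical is the unproven element. The step needs regioselectivity (aryl on CH2, oxygen on CH), secured by radical addition to the unsubstituted alkene terminus, and chemoselectivity between the two alkenes, secured by the faster addition of aryl radicals to the monosubstituted C=C than to the remote (E)-1,2-disubstituted one; the methyl ether keeps the phenol from chelating copper and from azo coupling.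

**Step 3**
Reactants: 5 (R)-8-methoxy-3-[(E)-pentadec-6-en-1-yl]isochroman-1-one
Product: 6 (R)-8-hydroxy-3-[(E)-pentadec-6-en-1-yl]isochroman-1-one (target)
Conditions: BCl3, CH2Cl2, −78 → 0 °C; then H2O
Reagents that add atoms: none
Why: Chelation-assisted Lewis-acid ether cleavage, in which BCl3 binds between the lactone carbonyl and the peri methoxy oxygen and chloride removes the methyl group by SN2 attack, a standard way to unmask 8-hydroxy-3,4-dihydroisocoumarins that should leave the lactone, the remote alkene and the C3 stereocentre (not involved) unchanged.

**Compound list**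

1 | elaidic acid, (E)-octadec-9-enoic acid | CCCCCCCC/C=C/CCCCCCCC(=O)O | starting material
2 | (E)-heptadeca-1,8-diene | CCCCCCCC/C=C/CCCCCC=C | intermediate
3 | 2-amino-6-methoxybenzoic acid | COc1cccc(N)c1C(=O)O | starting material
4 | 2-diazonio-6-methoxybenzoate (zwitterion) | COc1cccc([N+]#N)c1C(=O)[O-] | intermediate
5 | (R)-8-methoxy-3-[(E)-pentadec-6-en-1-yl]isochroman-1-one | CCCCCCCC/C=C/CCCCC[C@@H]1Cc2cccc(OC)c2C(=O)O1 | intermediate
6 | (R)-8-hydroxy-3-[(E)-pentadec-6-en-1-yl]isochroman-1-one | CCCCCCCC/C=C/CCCCC[C@@H]1Cc2cccc(O)c2C(=O)O1 | target

**Step count and risks**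

Total step count: 3. Longest linear sequence: 3 steps (1 → 2 → 5 → 6); compound 3 enters in step 2.

Steps most likely to fail:

1. Step 2 (proposed new method). The processes at risk are weak facial discrimination of the unactivated secondary C3 radical at copper (loss of enantiopurity), oxidative elimination of the alkyl–copper intermediate to alkenes, and capture of the C3 radical by a second diazonium ion instead of C–O bond formation. The fallback uses known chemistry and sets out from 2. Platinum-catalysed enantioselective diboration, which touches only the monosubstituted alkene [Pt(dba)3, TADDOL-derived aryl phosphonite, B2pin2, THF, 60 °C], should give (S,E)-2,2′-(heptadec-8-ene-1,2-diyl)bis(4,4,5,5-tetramethyl-1,3,2-dioxaborolane) F1. In the same flask, Suzuki–Miyaura coupling of the primary C–B bond with commercial methyl 2-bromo-6-methoxybenzoate [Pd(OAc)2, RuPhos, KOH, THF–H2O, 70 °C] should give methyl 2-methoxy-6-[(R,E)-2-(4,4,5,5-tetramethyl-1,3,2-dioxaborolan-2-yl)heptadec-8-en-1-yl]benzoate F2. Oxidation with NaOH/H2O2 (retention at C3) should give methyl 2-[(R,E)-2-hydroxyheptadec-8-en-1-yl]-6-methoxybenzoate F3. TsOH in toluene then closes the lactone, and the route is rejoined at 5. In this fallback C3 is set by the diboration ligand and O2–C3 arises from the C–B oxidation.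

2. Step 1. The process at risk is cobalt-hydride-mediated migration of the new terminal double bond into the chain, or E/Z scrambling of C8=C9; either would give alkene isomers that are hard to separate. The fallback sets out from 1 and uses a Barton decarboxylation–selenoxide elimination sequence. Acid 1 is esterified with N-hydroxypyridine-2-thione (N,N′-dicyclohexylcarbodiimide, CH2Cl2, dark) to 2-thioxopyridin-1(2H)-yl (E)-octadec-9-enoate F4. Photolysis of this ester with PhSeSePh should give (E)-heptadec-8-en-1-yl phenyl selenide F5. H2O2 then gives (E)-heptadec-8-en-1-yl phenyl selenoxide F6, whose syn-elimination at rt places the double bond regiospecifically at the chain end, and the route is rejoined at 2.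

3. Step 3. The processes at risk are addition of HCl to, or acid-induced migration of, the C6′=C7′ alkene, and incomplete ether cleavage. The fallback avoids the ether altogether and sets out from 2. The bis(boronate) F1 is made as in the fallback to step 2 and coupled under the same Pd(OAc)2/RuPhos/KOH conditions with methyl 2-bromo-6-hydroxybenzoate, whose phenol travels as its phenoxide. This should give methyl 2-hydroxy-6-[(R,E)-2-(4,4,5,5-tetramethyl-1,3,2-dioxaborolan-2-yl)heptadec-8-en-1-yl]benzoate F7. NaOH/H2O2 should then give methyl 2-hydroxy-6-[(R,E)-2-hydroxyheptadec-8-en-1-yl]benzoate F8, and TsOH-mediated lactonization rejoins the route directly at 6.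

**Further compounds**

F1 | step 2 | (S,E)-2,2′-(heptadec-8-ene-1,2-diyl)bis(4,4,5,5-tetramethyl-1,3,2-dioxaborolane) | CCCCCCCC/C=C/CCCCC[C@@H](B1OC(C)(C)C(C)(C)O1)CB1OC(C)(C)C(C)(C)O1
F2 | step 2 | methyl 2-methoxy-6-[(R,E)-2-(4,4,5,5-tetramethyl-1,3,2-dioxaborolan-2-yl)heptadec-8-en-1-yl]benzoate | CCCCCCCC/C=C/CCCCC[C@@H](B1OC(C)(C)C(C)(C)O1)Cc1cccc(OC)c1C(=O)OC
F3 | step 2 | methyl 2-[(R,E)-2-hydroxyheptadec-8-en-1-yl]-6-methoxybenzoate | CCCCCCCC/C=C/CCCCC[C@@H](O)Cc1cccc(OC)c1C(=O)OC
F4 | step 1 | 2-thioxopyridin-1(2H)-yl (E)-octadec-9-enoate | CCCCCCCC/C=C/CCCCCCCC(=O)ON1C=CC=CC1=S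
F5 | step 1 | (E)-heptadec-8-en-1-yl phenyl selenide | CCCCCCCC/C=C/CCCCCCC[Se]c1ccccc1
F6 | step 1 | (E)-heptadec-8-en-1-yl phenyl selenoxide | CCCCCCCC/C=C/CCCCCCC[Se](=O)c1ccccc1
F7 | step 3 | methyl 2-hydroxy-6-[(R,E)-2-(4,4,5,5-tetramethyl-1,3,2-dioxaborolan-2-yl)heptadec-8-en-1-yl]benzoate | CCCCCCCC/C=C/CCCCC[C@@H](B1OC(C)(C)C(C)(C)O1)Cc1cccc(O)c1C(=O)OC
F8 | step 3 | methyl 2-hydroxy-6-[(R,E)-2-hydroxyheptadec-8-en-1-yl]benzoate | CCCCCCCC/C=C/CCCCC[C@@H](O)Cc1cccc(O)c1C(=O)OC
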